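The runs are simulated for substances that don't exist, noise included.

If I followed one molecule of left-handed substrate, it stood at a fork at each moment: couple to left-handed product, or flip to right-handed substrate.

in all of them: free catalyst 15 mol%
- Wednesday's: left-handed substrate 0.75 M; right-handed substrate 0.75 M; solid reagent 2.5 equiv; run made earlier
- flask: left-handed substrate 0.50 M; right-handed substrate 0.50 M; solid reagent 2.50 equiv; time 10 d

Wednesday's run (percent of the left-handed substrate and right-handed substrate together charged)

| time / h | left-handed product / % | right-handed product / % | left-handed substrate / % |
|---|---|---|---|
| 4.00 | 0.6 | 0 | 49.3 |
| 12.0 | 2.5 | 0.1 | 47.7 |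
| 20.0 | 5.7 | 0.3 | 44.7 |
| 30.0 | 8.6 | 0.7 | 42.2 |
| 50.0 | 15.2 | 0.7 | 36.4 |

(standard deviation of a reading: 0.3 percentage points)

- left-handed product and right-handed product together, in percent of the left-handed substrate and right-handed substrate charged together, at 10 d
- excess of left-handed product over right-handed product in the product at 10 d
- whether the exchange between left-handed substrate and right-handed substrate keeps pace with the reaction: how far the product's excess at 10 d gets from its value without exchange to its value with instant exchange (above 80% keeps pace, below 20% hardly takes part, else lags behind)

- free catalyst is single-handed; left-handed substrate and right-handed substrate are mirror images of each other, charged as a racemate, each of them at the stated concentration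
- given per volume of solution although it is solid: solid reagent
- at the start none of the solid reagent is in solution
- an excess is below zero if the other one leads
- no earlier run changes the charge of free catalyst; that part of a forecast is a guess

Wednesday's run started slowly, with 0.6% of left-handed product after 4.00 h, and none of the solid reagent was in solution at the start. Between 20.0 h and 50.0 h of that run, I read coupling as taking 0.00781 h⁻¹ of the left-handed substrate present.

Flip showed in the balance. In Wednesday's run, left-handed substrate and left-handed product together read 51.6% at 50.0 h, above the 50% charged, while right-handed substrate, taken from the balance, led left-handed substrate by about 5.4 percentage points on average at 20.0 h and 30.0 h. So I read flip as 0.00587 h⁻¹, roughly, given a scatter of 0.3 points.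

That made 57.1% the coupling share of Wednesday's run: the chance that a molecule leaving left-handed substrate couples rather than flips.

For the new flask, I slowed coupling by the factor 0.667, which was a guess, and left flip alone. Coupling then fell to 0.00521 h⁻¹, slower than flip, and the share fell to 47.0%. I expected exchange to lag.

The forecast said 42% of product at an excess of 87%, with exchange lags behind, reasoning “I guess that all rate constants scale with it”, so unlike me it lowered flip too.

The flask gave 58.2% at an excess of 90.9%, and exchange lags behind, getting 63% of the way.

    coupling partner + free catalyst + left-handed substrate → free catalyst + left-handed product (k = 0.0290 M⁻² min⁻¹)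
    coupling partner + free catalyst + right-handed substrate → free catalyst + right-handed product (k = 9.10 × 10⁻⁴ M⁻² min⁻¹)
    left-handed substrate ⇌ right-handed substrate (k = 1.10 × 10⁻⁴ min⁻¹)
    solid reagent ⇌ coupling partner, rate k4*(cs4 - [coupling partner]) while solid is left; crystals form when [coupling partner] > cs4 (solubility = 0.390 M, k = 3.30 × 10⁻⁴ min⁻¹)
    2 free catalyst → spent catalyst A (k = 0.00170 M⁻¹ min⁻¹)
    coupling partner + free catalyst → spent catalyst B (k = 3.80 × 10⁻⁵ M⁻¹ min⁻¹)

At 10.0 d in the flask, the half-life of left-handed substrate by coupling was 3.7 d against 4.4 d by flip (forward rate, the way back not counted), a coupling share at that moment of 54.3%, with coupling then at 0.00781 h⁻¹ where the forecast had 0.0051 per hour. In the neighbour charged with 0.620 equiv of solid reagent, the coupling share at that time was 3.60%, with 30.0% of product made.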